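**Plan**
1. Retrosynthesis: take off the two crotonates, return the C1 ketone to a silyl-protected carbinol and remove the C13 methylene. Then cut, in one operation, the lactone O–C12 bond and the ring bond C5–C6, which opens both rings to the acyclic (Z)-dienyl aldehyde ester 16.
2. Enabling feature: the ten-membered ring holds the run O–C6H–C5H2–C4H(CH3)–C3H=C2H, with oxygen and methyl 1,3-anti and the alkene directly behind the methyl-bearing carbon. This is the product pattern of the nickel-catalysed reductive homoallylation of an aldehyde by a 2-methyl-1,3-diene. The C12 ester sits γ to O6, so the five-membered lactone ring closes on the new oxygen.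
3. Compound 16 is cut further at C6–C7 (nitromethane as formyl anion), C7=C11 (olefination), C1–C2 (alkynyl addition), and C1–C10 and C10–C14 (two Grignard additions). This leads back to L-tartrate, which supplies C7–C10.
4. Forward: the tartrate core grows first at C10/C1 to the (Z)-diene, then at C7 to the aldehyde ester. Step 12 forms the carbocycle and the lactone together. Methylenation, crotonylation and C1 oxidation finish the route.
5. Stereochemistry: C8 and C9 come from L-tartaric acid, C10 from chelate-controlled addition, C7 from allylic-strain-controlled conjugate addition, and C6 and C4 from the key step. The Z alkene comes from cis semi-reduction of an enyne, and the E crotonates from (E)-crotonic anhydride.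

Key step: step 12

Remark on locants: germacrane numbering is used. C1 is the ketone carbon, C2=C3 the Z alkene, C4 the CH(CH3) with methyl C15, C5 the CH2 and C6 the lactone carbinol. C7 is the ring-fusion CH, C8 and C9 the crotonate carbons, C10 the tertiary carbinol with methyl C14, and C11/C12/C13 the lactone α-carbon, carbonyl and methylene. The target is (2Z,4R,6R,7S,8S,9R,10S).

Remark on the chemistry (assumption): the C1 carbinol centre made in step 5 is temporary and is erased in step 17. The route is drawn for the chelate-controlled (1S) epimer (O1 syn to O10); the (1R) epimer would converge on the same ketone.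

**Step 1**
Reactants: 1 dimethyl (4R,5R)-2,2-dimethyl-1,3-dioxolane-4,5-dicarboxylate (dimethyl 2,3-O-isopropylidene-L-tartrate)
Product: 2 (4R,5R)-N,N'-dimethoxy-N,N',2,2-tetramethyl-1,3-dioxolane-4,5-dicarboxamide (bis-Weinreb amide)
Conditions: MeNH(OMe)·HCl (3 equiv), iPrMgCl (6 equiv), THF, −20 to 0 °C
Reagents that add atoms: N,O-dimethylhydroxylamine hydrochloride, CNOC.Cl
Why: Weinreb aminolysis of both esters by the chloromagnesium amide should be fast at low temperature and should leave the two α-alkoxy centres (C8, C9) of the more stable trans-dioxolane untouched.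

**Step 2**
Reactants: 2 bis-Weinreb amide
Product: 3 (4R,5R)-5-acetyl-N-methoxy-N,2,2-trimethyl-1,3-dioxolane-4-carboxamide (keto amide; acetyl = C10 and C14)
Conditions: MeMgBr (1.05 equiv), THF, −78 to −40 °C; aq. NH4Cl
Reagents that add atoms: methylmagnesium bromide, C[Mg]Br
Why: In this Weinreb ketone synthesis the magnesium-chelated tetrahedral adduct lasts until work-up and its charge slows attack on the second amide, and because the two amides of C2-symmetric 2 are homotopic, mono-addition should give one compound.

**Step 3**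
Reactants: 3 keto amide
Product: 4 (4R,5R)-5-[(2R)-2-hydroxybut-3-en-2-yl]-N-methoxy-N,2,2-trimethyl-1,3-dioxolane-4-carboxamide (vinyl carbinol; C10–OH syn to O9)
Conditions: MgBr2·OEt2, CH2Cl2, −78 °C; CH2=CHMgBr (THF), −78 °C; aq. NH4Cl
Reagents that add atoms: vinylmagnesium bromide, C=C[Mg]Br
Why: In this Cram-chelate Grignard addition to an α-alkoxy ketone, magnesium ties the ketone oxygen to O9 and the vinyl group enters from the face bearing H9 rather than C8, which sets C10 as in the target, while at −78 °C the ketone should react far faster than the Weinreb amide.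

**Step 4**
Reactants: 4 vinyl carbinol
Product: 6 (4R,5R)-5-[(2S)-2-hydroxy-1-oxopropan-2-yl]-N-methoxy-N,2,2-trimethyl-1,3-dioxolane-4-carboxamide (α-hydroxy aldehyde; CHO = C1), via ozonide 5 (not isolated)
Conditions: O3, CH2Cl2, −78 °C; then Me2S, −78 °C to rt
Reagents that add atoms: ozone, [O-][O+]=O
Why: Ozonolysis with reductive work-up cleaves the only alkene and turns the inner vinyl carbon into the C1 aldehyde, and C10 is quaternary so it cannot epimerise.

**Step 5**
Reactants: 6 α-hydroxy aldehyde; 7 2-methylbut-1-en-3-yne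
Product: 9 (4R,5R)-5-[(2R,3S)-2,3-dihydroxy-6-methylhept-6-en-4-yn-2-yl]-N-methoxy-N,2,2-trimethyl-1,3-dioxolane-4-carboxamide (enyne diol; (1S), O1 syn to O10), via alkynylmagnesium bromide 8 (not isolated)
Conditions: 7 (3 equiv), EtMgBr (3 equiv), THF, 0 °C to rt; then 6, −78 to −30 °C; aq. NH4Cl
Reagents that add atoms: 2-methylbut-1-en-3-yne (7), C=C(C)C#C
Why: In this alkynyl Grignard addition under Cram-chelate control, the first equivalent forms the C10 magnesium alkoxide, which chelates the aldehyde so that the alkynyl group enters past the methyl group to give the temporary (1S) carbinol, and the aldehyde should outrun the Weinreb amide at low temperature.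

**Step 6**
Reactants: 9 enyne diol
Product: 10 (4R,5R)-5-[(2R,3S,4Z)-2,3-dihydroxy-6-methylhepta-4,6-dien-2-yl]-N-methoxy-N,2,2-trimethyl-1,3-dioxolane-4-carboxamide ((Z)-dienyl diol)
Conditions: Zn dust activated with Cu(OAc)2 and AgNO3, MeOH/H2O 1:1, rt to 40 °C
Reagents that add atoms: none
Why: Zn(Cu/Ag) semi-reduction of a conjugated enyne, helped by the propargylic hydroxyl, delivers both hydrogens to one side of the alkyne and should give the Z alkene C2=C3 without touching the isopropenyl group, the N–O bond or the acetonide.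

**Step 7**
Reactants: 10 (Z)-dienyl diol
Product: 11 bis-TBS ether of 10 (O1 and O10 silylated; all centres unchanged)
Conditions: TBSOTf (3 equiv), 2,6-lutidine, CH2Cl2, 0 °C to rt
Reagents that add atoms: tert-butyldimethylsilyl triflate, CC(C)(C)[Si](C)(C)OS(=O)(=O)C(F)(F)F
Why: Silyl triflate silylation covers the secondary and the hindered tertiary hydroxyl in one operation under non-acidic conditions that the dienyl carbinol tolerates.

**Step 8**
Reactants: 11 bis-TBS Weinreb amide
Product: 12 C7 aldehyde (11 with C(=O)N(OMe)Me reduced to CHO)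
Conditions: iBu2AlH, THF, −78 °C; aq. potassium sodium tartrate
Reagents that add atoms: none
Why: Weinreb amide reduction stops at the aluminium-chelated hemiaminal, which releases the aldehyde only on work-up, and C8 holds because the trans-dioxolane is the more stable epimer.

**Step 9**
Reactants: 12 C7 aldehyde
Product: 13 methyl (Z)-enoate (C8–C7H=C11H–C12O2Me, Z)
Conditions: (CF3CH2O)2P(O)CH2CO2Me, KN(SiMe3)2, 18-crown-6, THF, −78 °C
Reagents that add atoms: methyl bis(2,2,2-trifluoroethyl)phosphonoacetate, COC(=O)CP(=O)(OCC(F)(F)F)OCC(F)(F)F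
Why: The Still–Gennari olefination is under kinetic control and should give the Z enoate, which is chosen because it maximises allylic strain for the next step.

**Step 10**
Reactants: 13 methyl (Z)-enoate
Product: 14 nitro ester (methyl 4-nitrobutanoate carrying the chain at C7; (7S), nitromethyl group syn to O8)
Conditions: MeNO2 (10 equiv), DBU (0.3 equiv), MeCN, 0 °C to rt
Reagents that add atoms: nitromethane, C[N+](=O)[O-]
Why: In this Michael addition of nitronate, the rotamer of the Z enoate that minimises A(1,3) strain has H8 eclipsing the alkene, so the nucleophile comes anti to the bulky C8–C9 bond and sets C7 with the nitromethyl group syn to O8, as is known for acetonide-protected γ,δ-dialkoxy enoates.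

**Step 11**
Reactants: 14 nitro ester
Product: 16 aldehyde ester (C6HO and CH2CO2Me on C7; C1, C7–C10 unchanged), via sodium nitronate 15 (not isolated)
Conditions: NaOMe, MeOH, 0 °C; then aq. TiCl3, NH4OAc buffer (pH 5–6), THF, 0 °C
Reagents that add atoms: water, O
Why: In this reductive Nef reaction, trivalent titanium reduces the nitronate to the imine, which hydrolyses at a pH mild enough to keep the C7 centre, the acetonide, the silyl ethers and the diene.

**Step 12**
Reactants: 16 aldehyde ester
Product: 19 ten-membered lactone ((1S); C4, C6–C10 as in the target; 8,9-acetonide, 1,10-bis-TBS, C11H2), via diethylborinate 17 (not isolated), via hydroxy ester 18 (not isolated)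
Conditions: Ni(acac)2 (20 mol %), Et3B (3 equiv), THF, 30 °C, 16 added over 12 h (final 2 mM); aq. NaHCO3; then PPTS (cat.), toluene, 50 °C
Reagents that add atoms: none
Why: Proposed new method: Et3B reduces Ni(acac)2 to zerovalent nickel, which binds the diene and the boron-activated aldehyde of 16, joins C5 to C6 by oxidative cyclisation to an oxanickelacycle with an η3-allyl over C4–C3–C2, takes an ethyl group from boron, loses ethylene by β-hydride elimination and puts the hydride on C4 by reductive elimination, giving borinate 17. The closest known reaction type is the nickel-catalysed reductive homoallylation of aldehydes with 1,3-dienes, known intermolecularly (isoprene gives 1,3-anti 3-methylpent-4-en-1-ols) and intramolecularly only for five- to seven-membered rings closed at the tethered diene terminus; closure of a ten-membered ring through the free terminus is the untested extension. The carbocycle closes in a 10-endo mode, all four diene carbons ending in the ring, and after hydrolysis to 18 the γ-lactone closes 5-exo-trig by attack of O6 on the C12 ester. C6 is set by Felkin–Anh approach of C5 anti to the C7–C8 bond, which gives the trans H6/H7 fusion, and C4 is set because the hydride leaves a nickel atom held by O6, so H4 and O6 end on the same side of the zigzag chain and methyl and oxygen are 1,3-anti, the only arrangement in which the C7-to-C2 tether can span two cis positions of the nickelacycle. The step needs attack at C5 and not at C2 (seven-membered ring), which the substrate secures by the 2-methyl-4-alkyl diene pattern that makes the unsubstituted C5H2 terminus both the most nucleophilic and the least hindered while C2 is shielded by the C1 silyl ether and quaternary C10. It also needs retention of the Z alkene, carried through as the anti-allyl because syn/anti exchange would demand a σ-bond from nickel to crowded C2 and because the Z cyclodecene is the less strained isomer, and it needs slow addition to hold oligomerisation down.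

**Step 13**
Reactants: 19 ten-membered lactone
Product: 22 α-methylene lactone (19 with C11=C13H2), via Mannich base 20 (not isolated), via ammonium iodide 21 (not isolated)
Conditions: LiN(iPr)2, THF, −78 °C; Me2N=CH2 I, −78 °C to rt; then MeI, MeOH, rt; then aq. NaHCO3/CH2Cl2
Reagents that add atoms: Eschenmoser's salt (N,N-dimethylmethyleneiminium iodide), C=[N+](C)C.[I-]
Why: In this Eschenmoser methylenation (Mannich reaction of the lactone enolate, quaternisation, elimination), C11 carries the only acidic C–H, no leaving group sits β to the enolate, and the C11 centre formed in passing (attack anti to C8) becomes sp2.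

**Step 14**
Reactants: 22 α-methylene lactone
Product: 23 8,9-diol (acetonide removed; both TBS ethers kept)
Conditions: CeCl3·7H2O, oxalic acid (cat.), MeCN, rt
Reagents that add atoms: none
Why: Mild acid-catalysed ketal hydrolysis under conditions known to spare TBS ethers should free only O8 and O9, because the silyl ethers at C1 (neopentyl-like) and C10 (tertiary) are strongly hindered.

**Step 15**
Reactants: 23 8,9-diol
Product: 24 8,9-bis[(E)-but-2-enoate]
Conditions: (E)-crotonic anhydride (6 equiv), DMAP, Et3N, CH2Cl2, 0 °C to rt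
Reagents that add atoms: (E)-crotonic anhydride, C/C=C/C(=O)OC(=O)/C=C/C
Why: DMAP-catalysed acylation with the anhydride avoids the vinylketene pathway of crotonyl chloride and so keeps the conjugated E ester, and O8H and O9H are the only free hydroxyls.

**Step 16**
Reactants: 24 bis-crotonate
Product: 25 1,10-diol (both TBS groups removed; (1S) allylic alcohol and C10 tertiary alcohol)
Conditions: HF·pyridine, pyridine, THF, 0 °C to rt
Reagents that add atoms: none
Why: Fluoride-driven Si–O cleavage in a buffered, weakly acidic medium should not promote acyl migration, translactonisation or conjugate addition.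

**Step 17**
Reactants: 25 1,10-diol
Product: 26 target CNP0223772.1
Conditions: Dess–Martin periodinane, CH2Cl2, 0 °C to rt
Reagents that add atoms: none
Why: Dess–Martin oxidation turns the secondary allylic alcohol into the Z enone and erases the temporary C1 centre, while the tertiary C10–OH cannot be oxidised and the neutral conditions leave C4, the Z alkene and the esters alone.

**Compound list**
1 | dimethyl (4R,5R)-2,2-dimethyl-1,3-dioxolane-4,5-dicarboxylate | COC(=O)[C@@H]1OC(C)(C)O[C@H]1C(=O)OC | starting material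
2 | bis-Weinreb amide | CON(C)C(=O)[C@@H]1OC(C)(C)O[C@H]1C(=O)N(C)OC | intermediate
3 | keto amide | CC(=O)[C@@H]1OC(C)(C)O[C@H]1C(=O)N(C)OC | intermediate
4 | vinyl carbinol | C=C[C@@](C)(O)[C@@H]1OC(C)(C)O[C@H]1C(=O)N(C)OC | intermediate
5 | ozonide of 4 (epimers at the trioxolane CH) | C1OOC(O1)[C@@](C)(O)[C@@H]2OC(C)(C)O[C@H]2C(=O)N(C)OC | intermediate
6 | α-hydroxy aldehyde | O=C[C@@](C)(O)[C@@H]1OC(C)(C)O[C@H]1C(=O)N(C)OC | intermediate
7 | 2-methylbut-1-en-3-yne | C=C(C)C#C | starting material
8 | (3-methylbut-3-en-1-yn-1-yl)magnesium bromide | C=C(C)C#C[Mg]Br | intermediate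
9 | enyne diol | C=C(C)C#C[C@H](O)[C@@](C)(O)[C@@H]1OC(C)(C)O[C@H]1C(=O)N(C)OC | intermediate
10 | (Z)-dienyl diol | C=C(C)/C=C\[C@H](O)[C@@](C)(O)[C@@H]1OC(C)(C)O[C@H]1C(=O)N(C)OC | intermediate
11 | bis-TBS Weinreb amide | C=C(C)/C=C\[C@H](O[Si](C)(C)C(C)(C)C)[C@@](C)(O[Si](C)(C)C(C)(C)C)[C@@H]1OC(C)(C)O[C@H]1C(=O)N(C)OC | intermediate
12 | C7 aldehyde | C=C(C)/C=C\[C@H](O[Si](C)(C)C(C)(C)C)[C@@](C)(O[Si](C)(C)C(C)(C)C)[C@@H]1OC(C)(C)O[C@H]1C=O | intermediate
13 | methyl (Z)-enoate | C=C(C)/C=C\[C@H](O[Si](C)(C)C(C)(C)C)[C@@](C)(O[Si](C)(C)C(C)(C)C)[C@@H]1OC(C)(C)O[C@H]1/C=C\C(=O)OC | intermediate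
14 | nitro ester | C=C(C)/C=C\[C@H](O[Si](C)(C)C(C)(C)C)[C@@](C)(O[Si](C)(C)C(C)(C)C)[C@@H]1OC(C)(C)O[C@H]1[C@@H](CC(=O)OC)C[N+](=O)[O-] | intermediate
15 | sodium nitronate of 14 | C=C(C)/C=C\[C@H](O[Si](C)(C)C(C)(C)C)[C@@](C)(O[Si](C)(C)C(C)(C)C)[C@@H]1OC(C)(C)O[C@H]1[C@@H](CC(=O)OC)C=[N+]([O-])[O-].[Na+] | intermediate
16 | aldehyde ester (cyclisation precursor) | C=C(C)/C=C\[C@H](O[Si](C)(C)C(C)(C)C)[C@@](C)(O[Si](C)(C)C(C)(C)C)[C@@H]1OC(C)(C)O[C@H]1[C@@H](CC(=O)OC)C=O | intermediate
17 | ten-membered O6-diethylborinate | CCB(CC)O[C@@H]1C[C@@H](C)/C=C\[C@H](O[Si](C)(C)C(C)(C)C)[C@@](C)(O[Si](C)(C)C(C)(C)C)[C@@H]2OC(C)(C)O[C@H]2[C@H]1CC(=O)OC | intermediate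
18 | ten-membered hydroxy ester | O[C@@H]1C[C@@H](C)/C=C\[C@H](O[Si](C)(C)C(C)(C)C)[C@@](C)(O[Si](C)(C)C(C)(C)C)[C@@H]2OC(C)(C)O[C@H]2[C@H]1CC(=O)OC | intermediate
19 | ten-membered lactone | C1C(=O)O[C@@H]2C[C@@H](C)/C=C\[C@H](O[Si](C)(C)C(C)(C)C)[C@@](C)(O[Si](C)(C)C(C)(C)C)[C@@H]3OC(C)(C)O[C@H]3[C@@H]12 | intermediate
20 | Mannich base (C11–CH2NMe2, trans to C8) | CN(C)C[C@@H]1C(=O)O[C@@H]2C[C@@H](C)/C=C\[C@H](O[Si](C)(C)C(C)(C)C)[C@@](C)(O[Si](C)(C)C(C)(C)C)[C@@H]3OC(C)(C)O[C@H]3[C@@H]12 | intermediate
21 | trimethylammonium iodide of 20 | C[N+](C)(C)C[C@@H]1C(=O)O[C@@H]2C[C@@H](C)/C=C\[C@H](O[Si](C)(C)C(C)(C)C)[C@@](C)(O[Si](C)(C)C(C)(C)C)[C@@H]3OC(C)(C)O[C@H]3[C@@H]12.[I-] | intermediate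
22 | α-methylene lactone | C=C1C(=O)O[C@@H]2C[C@@H](C)/C=C\[C@H](O[Si](C)(C)C(C)(C)C)[C@@](C)(O[Si](C)(C)C(C)(C)C)[C@@H]3OC(C)(C)O[C@H]3[C@@H]12 | intermediate
23 | 8,9-diol | C=C1C(=O)O[C@@H]2C[C@@H](C)/C=C\[C@H](O[Si](C)(C)C(C)(C)C)[C@@](C)(O[Si](C)(C)C(C)(C)C)[C@H](O)[C@@H](O)[C@@H]12 | intermediate
24 | 8,9-bis-crotonate | C=C1C(=O)O[C@@H]2C[C@@H](C)/C=C\[C@H](O[Si](C)(C)C(C)(C)C)[C@@](C)(O[Si](C)(C)C(C)(C)C)[C@H](OC(=O)/C=C/C)[C@@H](OC(=O)/C=C/C)[C@@H]12 | intermediate
25 | 1,10-diol | C=C1C(=O)O[C@@H]2C[C@@H](C)/C=C\[C@H](O)[C@@](C)(O)[C@H](OC(=O)/C=C/C)[C@@H](OC(=O)/C=C/C)[C@@H]12 | intermediate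
26 | CNP0223772.1 | C=C1C(=O)O[C@@H]2C[C@@H](C)/C=C\C(=O)[C@@](C)(O)[C@H](OC(=O)/C=C/C)[C@@H](OC(=O)/C=C/C)[C@@H]12 | target

Total step count: 17. Longest linear sequence: 17 (from 1).

**Steps most likely to fail**

**1. Step 12 (the proposed new method).** Several things may go wrong:
- The chain may oligomerise.
- The aldehyde may couple at the tethered diene terminus C2 and close a seven-membered ring.
- The anti-allyl nickel species may relax, so that the Z geometry is lost.
- The Z diene may bind nickel too weakly for turnover at high dilution.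

The fallback sets out from 6 and comes back at 19. It makes the C5–C6 bond by the established intermolecular homoallylation and closes the ring at C2=C3 by metathesis. Aldehyde 6 takes CH2=CHMgBr under the same chelate control to give the vinyl carbinol diol F1. TBSOTf/2,6-lutidine gives the bis-silyl ether F2, iBu2AlH gives the aldehyde F3, and Still–Gennari olefination gives the Z enoate F4. MeNO2/DBU gives the nitro ester F5, NaOMe gives the sodium nitronate F6, and buffered aq. TiCl3 turns this into the aldehyde ester F7. Ni(acac)2/Et3B with excess isoprene gives the diethylborinate F8, which is hydrolysed to the hydroxy ester F9 and lactonised with PPTS to the diene lactone F10. This sequence sets C6 (Felkin–Anh) and C4 (1,3-anti). Ring-closing metathesis of F10 with the second-generation Grubbs catalyst in dilute hot toluene then closes C2=C3, for which the ten-membered ring favours Z, and gives 19.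

**2. Step 11.** The aldehyde may epimerise at C7 or lose O8 by β-elimination. The nitronate may revert by retro-Michael loss of nitromethane, or the reduction may stall at the oxime stage. The fallback sets out from 13 and comes back at 16. It replaces the nitro group with a sulfur-based formyl anion. 2-Lithio-1,3-dithiane in THF/HMPA adds 1,4 to the Z enoate under the same allylic-strain control to give the dithiane ester F11. This is unmasked under neutral alkylative conditions (MeI, CaCO3, aq. MeCN) to 16.

**3. Step 14.** The C1 silyl ether may be lost together with the acetonide, or the lactone may migrate to the freed O8. The fallback sets out from 22 and comes back at 26. It drops protecting-group differentiation in favour of intrinsic reactivity differences. Aqueous HF in MeCN removes acetonide and both silyl groups to give the tetraol F12. MnO2 in CH2Cl2 oxidises only the allylic C1–OH to give the enone triol F13. (E)-Crotonic anhydride/DMAP then acylates the two secondary hydroxyls, but not the tertiary one, to give 26.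

**Further compounds**
F1 | step 12 | vinyl carbinol diol | C=C[C@H](O)[C@@](C)(O)[C@@H]1OC(C)(C)O[C@H]1C(=O)N(C)OC
F2 | step 12 | bis-silyl ether of F1 | C=C[C@H](O[Si](C)(C)C(C)(C)C)[C@@](C)(O[Si](C)(C)C(C)(C)C)[C@@H]1OC(C)(C)O[C@H]1C(=O)N(C)OC
F3 | step 12 | aldehyde from F2 | C=C[C@H](O[Si](C)(C)C(C)(C)C)[C@@](C)(O[Si](C)(C)C(C)(C)C)[C@@H]1OC(C)(C)O[C@H]1C=O
F4 | step 12 | Z enoate from F3 | C=C[C@H](O[Si](C)(C)C(C)(C)C)[C@@](C)(O[Si](C)(C)C(C)(C)C)[C@@H]1OC(C)(C)O[C@H]1/C=C\C(=O)OC
F5 | step 12 | nitro ester from F4 | C=C[C@H](O[Si](C)(C)C(C)(C)C)[C@@](C)(O[Si](C)(C)C(C)(C)C)[C@@H]1OC(C)(C)O[C@H]1[C@@H](CC(=O)OC)C[N+](=O)[O-]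
F6 | step 12 | sodium nitronate of F5 | C=C[C@H](O[Si](C)(C)C(C)(C)C)[C@@](C)(O[Si](C)(C)C(C)(C)C)[C@@H]1OC(C)(C)O[C@H]1[C@@H](CC(=O)OC)C=[N+]([O-])[O-].[Na+]
F7 | step 12 | aldehyde ester from F6 | C=C[C@H](O[Si](C)(C)C(C)(C)C)[C@@](C)(O[Si](C)(C)C(C)(C)C)[C@@H]1OC(C)(C)O[C@H]1[C@@H](CC(=O)OC)C=O
F8 | step 12 | diethylborinate from F7 and isoprene | C=C[C@H](O[Si](C)(C)C(C)(C)C)[C@@](C)(O[Si](C)(C)C(C)(C)C)[C@@H]1OC(C)(C)O[C@H]1[C@@H](CC(=O)OC)[C@@H](C[C@@H](C)C=C)OB(CC)CC
F9 | step 12 | hydroxy ester from F8 | C=C[C@H](O[Si](C)(C)C(C)(C)C)[C@@](C)(O[Si](C)(C)C(C)(C)C)[C@@H]1OC(C)(C)O[C@H]1[C@@H](CC(=O)OC)[C@@H](C[C@@H](C)C=C)O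
F10 | step 12 | diene lactone (metathesis precursor) | C=C[C@H](O[Si](C)(C)C(C)(C)C)[C@@](C)(O[Si](C)(C)C(C)(C)C)[C@@H]1OC(C)(C)O[C@H]1[C@H]2CC(=O)O[C@@H]2C[C@@H](C)C=C
F11 | step 11 | dithiane ester | C=C(C)/C=C\[C@H](O[Si](C)(C)C(C)(C)C)[C@@](C)(O[Si](C)(C)C(C)(C)C)[C@@H]1OC(C)(C)O[C@H]1[C@@H](CC(=O)OC)C2SCCCS2
F12 | step 14 | tetraol | C=C1C(=O)O[C@@H]2C[C@@H](C)/C=C\[C@H](O)[C@@](C)(O)[C@H](O)[C@@H](O)[C@@H]12
F13 | step 14 | enone triol | C=C1C(=O)O[C@@H]2C[C@@H](C)/C=C\C(=O)[C@@](C)(O)[C@H](O)[C@@H](O)[C@@H]12
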